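**Strategy.** The cyclohexane ring (C1 bears the methyl, C4 the side chain, C5 and C6 the oxygens) is cut at C3–C4 and C1–C6 into a (Z)-2-butenyl unit (C1–C3 plus the methyl) and a C4–C6 unit. One operation joins them: a (Z)-γ-chloroalkenyllithium acylates the ester of a lithium enolate derived from an α-silyloxy γ-keto ester (C1–C6) and the enolate closes the ring by allylic alkylation (C3–C4). This exploits the 1,3-relation between the carbonyl-level C6 and C4, which is α to the ketone that later becomes the C7 methylene. Inversion at C5, 1,2-reduction and hydroxyl-directed epoxidation then build the all-cis ring.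

Key step: step 5

Remark: the target is read as all-cis at C4 (side chain), C5 (ester oxygen), C6 (hydroxyl) and the epoxide oxygen, and 1,3-anti at the C8 and C10 oxygens; the catalyst antipodes in steps 1 and 9 are those expected to give 2R in 3 and 8S in 17.

Step 1
Reactants: 1 1,1-dimethoxypropan-2-one; 2 ethyl glyoxylate
Product: 3 ethyl (2R)-2-hydroxy-5,5-dimethoxy-4-oxopentanoate
Conditions: (S)-proline (20 mol %), DMSO, 4 °C → rt, 1 in excess
Reagents that add atoms: none
Why: Proline-catalysed direct aldol addition, in which only the methyl side of 1 can form the reactive enamine and the enamine/carboxylic acid transition state should deliver the glyoxylate from one face to give the 2R carbinol (the future C5).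

Step 2
Reactants: 3 ethyl (2R)-2-hydroxy-5,5-dimethoxy-4-oxopentanoate
Product: 4 ethyl (2R)-2-[(tert-butyldimethylsilyl)oxy]-5,5-dimethoxy-4-oxopentanoate
Conditions: TBSCl, imidazole, DMF, rt
Reagents that add atoms: tert-butyldimethylsilyl chloride, CC(C)(C)[Si](C)(C)Cl
Why: Standard silylation of the secondary alcohol gives a robust, non-chelating ether that tolerates the organolithium chemistry of step 5.

Step 3
Reactants: 5 but-2-yn-1-ol
Product: 7 (Z)-3-iodobut-2-en-1-ol, via cyclic alkenylaluminate 6 (not isolated)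
Conditions: NaAlH2(OCH2CH2OMe)2, THF, 0 °C; then I2, −78 °C → rt
Reagents that add atoms: iodine, II
Why: Hydroxyl-directed trans-hydroalumination places aluminium on C3 cis to the CH2O group and iodinolysis with retention should give the Z iodide.

Step 4
Reactants: 7 (Z)-3-iodobut-2-en-1-ol
Product: 8 (Z)-1-chloro-3-iodobut-2-ene
Conditions: N-chlorosuccinimide, PPh3, CH2Cl2, 0 °C
Reagents that add atoms: N-chlorosuccinimide, O=C1CCC(=O)N1Cl
Why: Appel-type chlorination of the primary allylic alcohol proceeds by SN2 at carbon without allylic transposition and leaves the alkene geometry untouched.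

Step 5
Reactants: 4 ethyl (2R)-2-[(tert-butyldimethylsilyl)oxy]-5,5-dimethoxy-4-oxopentanoate; 8 (Z)-1-chloro-3-iodobut-2-ene
Product: 12 (5S,6R)-6-[(tert-butyldimethylsilyl)oxy]-5-(2,2-dimethoxyacetyl)-2-methylcyclohex-2-en-1-one, via lithium enolate 9 (not isolated), via chloroalkenyllithium 10 (not isolated), via acyclic chloroenone enolate 11 (not isolated)
Conditions: 4, lithium diisopropylamide (1.05 equiv), THF, −78 °C; separately 8, t-BuLi (2.0 equiv), Et2O, −78 °C, then transferred (1.0 equiv) onto the enolate at −78 °C; DMPU, −78 → −20 °C; AcOH quench at −78 °C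
Reagents that add atoms: none
Why: Proposed new method: iodine–lithium exchange on 8 gives the configurationally stable γ-chloroalkenyllithium 10, which acylates the only free carbonyl of 9 (the ketone is masked as its lithium enolate) to forge the acyl–vinyl bond C1–C6, after which the enolate carbon of 11 displaces the allylic chloride to forge C3–C4; loss of ethoxide and the acidic quench give enone 12. The closest known reaction types are annulations with bifunctional ω-chloroalkenyl-lithium or -copper reagents (addition followed by cycloalkylation), Parham-type cycloacylation of lithiated halides by esters, and the protection of ketones as their enolates during organolithium additions. The single ring closes by a 6-(enolexo)-exo-tet alkylation, since O-alkylation would need an eight-membered ring. The new stereocentre C4 is set in this alkylation: allylic 1,3-strain keeps the C5–H bond in the enolate plane and the tether delivers the electrophile from the face opposite the silyloxy group, giving the trans-4,5 (diequatorial, also thermodynamically preferred) product, while C5 comes unchanged from 4. The step needs mono-addition to the ester (one equivalent of 10 at −78 °C onto the α-silyloxy ester, whose tetrahedral adduct should persist until 10 is consumed), retention of the alkene geometry of 10 so that the chloride can reach the enolate, and cyclisation faster than β-elimination of silanolate, which DMPU, low temperature and the cold acidic quench are meant to secure.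

Step 6
Reactants: 12 (5S,6R)-6-[(tert-butyldimethylsilyl)oxy]-5-(2,2-dimethoxyacetyl)-2-methylcyclohex-2-en-1-one
Product: 13 (5R,6R)-6-[(tert-butyldimethylsilyl)oxy]-5-(3,3-dimethoxyprop-1-en-2-yl)-2-methylcyclohex-2-en-1-one
Conditions: Zn, CH2Br2, TiCl4, THF/CH2Cl2, 0 °C → rt
Reagents that add atoms: dibromomethane, BrCBr
Why: Takai–Lombardo methylenation is non-basic, so it avoids enolisation next to the silyloxy group, and should select the saturated, acetal-activated C7 ketone over the hindered conjugated ring carbonyl.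

Step 7
Reactants: 13 (5R,6R)-6-[(tert-butyldimethylsilyl)oxy]-5-(3,3-dimethoxyprop-1-en-2-yl)-2-methylcyclohex-2-en-1-one
Product: 14 2-[(1R,6R)-6-[(tert-butyldimethylsilyl)oxy]-4-methyl-5-oxocyclohex-3-en-1-yl]prop-2-enal
Conditions: PPTS, acetone/H2O, 40 °C
Reagents that add atoms: water, O
Why: Mild acid hydrolysis of the allylic dimethyl acetal unveils the α-substituted acrolein (C8 aldehyde) while the secondary TBS ether should survive.

Step 8
Reactants: 15 3-hydroxy-3-methylbutan-2-one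
Product: 16 3-methyl-2,3-bis[(trimethylsilyl)oxy]but-1-ene
Conditions: TMSOTf (2.2 equiv), Et3N, CH2Cl2, 0 °C
Reagents that add atoms: trimethylsilyl trifluoromethanesulfonate, C[Si](C)(C)OS(=O)(=O)C(F)(F)F
Why: Soft enolisation and silylation give the only possible enol silane and cap the tertiary alcohol in the same operation.

Step 9
Reactants: 14 2-[(1R,6R)-6-[(tert-butyldimethylsilyl)oxy]-4-methyl-5-oxocyclohex-3-en-1-yl]prop-2-enal; 16 3-methyl-2,3-bis[(trimethylsilyl)oxy]but-1-ene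
Product: 17 (5R,6R)-6-[(tert-butyldimethylsilyl)oxy]-5-{(3S)-3-hydroxy-6-methyl-5-oxo-6-[(trimethylsilyl)oxy]hept-1-en-2-yl}-2-methylcyclohex-2-en-1-one
Conditions: acyloxyborane catalyst (20 mol %) made from BH3·THF and (2S,3S)-2-O-(2,6-diisopropoxybenzoyl)tartaric acid, EtCN, −78 °C; then citric acid, MeOH, 0 °C
Reagents that add atoms: none
Why: Catalytic enantioselective Mukaiyama aldol addition to the aldehyde (1,2-addition, the ring enone being far less reactive), with the catalyst antipode chosen for attack on the si face so that the C8 carbinol should form as 8S.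

Step 10
Reactants: 17 (5R,6R)-6-[(tert-butyldimethylsilyl)oxy]-5-{(3S)-3-hydroxy-6-methyl-5-oxo-6-[(trimethylsilyl)oxy]hept-1-en-2-yl}-2-methylcyclohex-2-en-1-one
Product: 18 (5R,6R)-6-[(tert-butyldimethylsilyl)oxy]-5-[(3S,5S)-3,5,6-trihydroxy-6-methylhept-1-en-2-yl]-2-methylcyclohex-2-en-1-one
Conditions: Me4NBH(OAc)3, MeCN/AcOH (1:1), −30 °C; then citric acid, MeOH, rt
Reagents that add atoms: none
Why: Evans–Saksena reduction delivers hydride intramolecularly from the C8 alkoxyborohydride to give the 1,3-anti diol (10S) without touching the enone, and the acidic methanol work-up removes the tertiary trimethylsilyl group.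

Step 11
Reactants: 18 (5R,6R)-6-[(tert-butyldimethylsilyl)oxy]-5-[(3S,5S)-3,5,6-trihydroxy-6-methylhept-1-en-2-yl]-2-methylcyclohex-2-en-1-one
Product: 19 (5R,6R)-6-[(tert-butyldimethylsilyl)oxy]-5-{(3S)-3-hydroxy-4-[(4S)-2,2,5,5-tetramethyl-1,3-dioxolan-4-yl]but-1-en-2-yl}-2-methylcyclohex-2-en-1-one
Conditions: 2,2-dimethoxypropane, PPTS, CH2Cl2, rt
Reagents that add atoms: 2,2-dimethoxypropane, COC(C)(C)OC
Why: Thermodynamic acetonide formation should take the C10/C11 1,2-diol (five-membered dioxolane) in preference to the anti-1,3-diol, leaving only the C8 hydroxyl free.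

Step 12
Reactants: 19 (5R,6R)-6-[(tert-butyldimethylsilyl)oxy]-5-{(3S)-3-hydroxy-4-[(4S)-2,2,5,5-tetramethyl-1,3-dioxolan-4-yl]but-1-en-2-yl}-2-methylcyclohex-2-en-1-one
Product: 20 (3S)-2-[(1R,6R)-6-[(tert-butyldimethylsilyl)oxy]-4-methyl-5-oxocyclohex-3-en-1-yl]-4-[(4S)-2,2,5,5-tetramethyl-1,3-dioxolan-4-yl]but-1-en-3-yl (2Z)-2-methylbut-2-enoate
Conditions: angelic acid, 2,4,6-trichlorobenzoyl chloride, Et3N, toluene, rt; then 19, 80 °C
Reagents that add atoms: angelic acid [(2Z)-2-methylbut-2-enoic acid], C/C=C(/C)C(=O)O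
Why: Yamaguchi esterification through the mixed anhydride acylates the only free hydroxyl with retention at C8, and omitting a nucleophilic catalyst should preserve the Z geometry of the angelate.

Step 13
Reactants: 20 (3S)-2-[(1R,6R)-6-[(tert-butyldimethylsilyl)oxy]-4-methyl-5-oxocyclohex-3-en-1-yl]-4-[(4S)-2,2,5,5-tetramethyl-1,3-dioxolan-4-yl]but-1-en-3-yl (2Z)-2-methylbut-2-enoate
Product: 21 (3S)-2-[(1R,6R)-6-hydroxy-4-methyl-5-oxocyclohex-3-en-1-yl]-4-[(4S)-2,2,5,5-tetramethyl-1,3-dioxolan-4-yl]but-1-en-3-yl (2Z)-2-methylbut-2-enoate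
Conditions: HF·pyridine, THF/pyridine, 0 °C → rt
Reagents that add atoms: none
Why: Buffered fluoride cleaves the secondary silyl ether while the acetonide and the angelate should survive.

Step 14
Reactants: 21 (3S)-2-[(1R,6R)-6-hydroxy-4-methyl-5-oxocyclohex-3-en-1-yl]-4-[(4S)-2,2,5,5-tetramethyl-1,3-dioxolan-4-yl]but-1-en-3-yl (2Z)-2-methylbut-2-enoate
Product: 22 (1S,6R)-3-methyl-6-{(3S)-3-{[(2Z)-2-methylbut-2-enoyl]oxy}-4-[(4S)-2,2,5,5-tetramethyl-1,3-dioxolan-4-yl]but-1-en-2-yl}-2-oxocyclohex-3-en-1-yl (2Z)-2-methylbut-2-enoate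
Conditions: angelic acid, PPh3, DIAD, toluene, 0 °C → rt
Reagents that add atoms: angelic acid [(2Z)-2-methylbut-2-enoic acid], C/C=C(/C)C(=O)O
Why: Mitsunobu esterification displaces the activated C5 hydroxyl (α to the ketone) by SN2 with inversion, turning the trans C4/C5 relation into cis and installing the second angelate.

Step 15
Reactants: 22 (1S,6R)-3-methyl-6-{(3S)-3-{[(2Z)-2-methylbut-2-enoyl]oxy}-4-[(4S)-2,2,5,5-tetramethyl-1,3-dioxolan-4-yl]but-1-en-2-yl}-2-oxocyclohex-3-en-1-yl (2Z)-2-methylbut-2-enoate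
Product: 23 (1S,6R)-6-{(3S,5S)-5,6-dihydroxy-6-methyl-3-{[(2Z)-2-methylbut-2-enoyl]oxy}hept-1-en-2-yl}-3-methyl-2-oxocyclohex-3-en-1-yl (2Z)-2-methylbut-2-enoate
Conditions: AcOH/H2O (4:1), 40 °C
Reagents that add atoms: none
Why: Acidic hydrolysis of the acetonide is placed at the enone stage, before the acid-sensitive allylic alcohol and epoxide exist.

Step 16
Reactants: 23 (1S,6R)-6-{(3S,5S)-5,6-dihydroxy-6-methyl-3-{[(2Z)-2-methylbut-2-enoyl]oxy}hept-1-en-2-yl}-3-methyl-2-oxocyclohex-3-en-1-yl (2Z)-2-methylbut-2-enoate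
Product: 24 (1S,2R,6R)-6-{(3S,5S)-5,6-dihydroxy-6-methyl-3-{[(2Z)-2-methylbut-2-enoyl]oxy}hept-1-en-2-yl}-2-hydroxy-3-methylcyclohex-3-en-1-yl (2Z)-2-methylbut-2-enoate
Conditions: NaBH4, CeCl3·7H2O, MeOH, −78 °C
Reagents that add atoms: none
Why: Luche 1,2-reduction, in which hydride should attack axially and anti to the pseudoaxial C5 acyloxy group (Felkin–Anh), gives the C6 alcohol cis to the C5 ester and leaves the esters untouched.

Step 17
Reactants: 24 (1S,2R,6R)-6-{(3S,5S)-5,6-dihydroxy-6-methyl-3-{[(2Z)-2-methylbut-2-enoyl]oxy}hept-1-en-2-yl}-2-hydroxy-3-methylcyclohex-3-en-1-yl (2Z)-2-methylbut-2-enoate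
Product: 25 (1S,2S,3S,4R,6R)-4-{(3S,5S)-5,6-dihydroxy-6-methyl-3-{[(2Z)-2-methylbut-2-enoyl]oxy}hept-1-en-2-yl}-2-hydroxy-1-methyl-7-oxabicyclo[4.1.0]heptan-3-yl (2Z)-2-methylbut-2-enoate
Conditions: VO(acac)2 (5 mol %), t-BuOOH, CH2Cl2, 0 °C
Reagents that add atoms: tert-butyl hydroperoxide, CC(C)(C)OO
Why: Hydroxyl-directed vanadium-catalysed epoxidation delivers oxygen syn to the C6 hydroxyl on the trisubstituted ring alkene, which should react far faster than the side-chain 1,1-disubstituted alkene bearing an allylic ester.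

**Compound list**

1 | 1,1-dimethoxypropan-2-one | CC(=O)C(OC)OC | starting material
2 | ethyl glyoxylate | CCOC(=O)C=O | starting material
3 | ethyl (2R)-2-hydroxy-5,5-dimethoxy-4-oxopentanoate | CCOC(=O)[C@H](O)CC(=O)C(OC)OC | intermediate
4 | ethyl (2R)-2-[(tert-butyldimethylsilyl)oxy]-5,5-dimethoxy-4-oxopentanoate | CCOC(=O)[C@H](O[Si](C)(C)C(C)(C)C)CC(=O)C(OC)OC | intermediate
5 | but-2-yn-1-ol | CC#CCO | starting material
6 | sodium 2,2-bis(2-methoxyethoxy)-3-methyl-2,5-dihydro-1,2-oxaluminol-2-uide (cyclic alkenylaluminate, not isolated) | CC1=CCO[Al-]1(OCCOC)OCCOC.[Na+] | intermediate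
7 | (Z)-3-iodobut-2-en-1-ol | C/C(I)=C/CO | intermediate
8 | (Z)-1-chloro-3-iodobut-2-ene | C/C(I)=C/CCl | intermediate
9 | lithium (2Z,4R)-4-[(tert-butyldimethylsilyl)oxy]-5-ethoxy-1,1-dimethoxy-5-oxopent-2-en-2-olate (not isolated) | [Li+].[O-]/C(=C\[C@@H](O[Si](C)(C)C(C)(C)C)C(=O)OCC)C(OC)OC | intermediate
10 | [(E)-4-chlorobut-2-en-2-yl]lithium, lithium cis to the chloromethyl group (not isolated) | C/C([Li])=C/CCl | intermediate
11 | lithium (2Z,4R,6Z)-4-[(tert-butyldimethylsilyl)oxy]-8-chloro-1,1-dimethoxy-6-methyl-5-oxoocta-2,6-dien-2-olate (not isolated) | [Li+].[O-]/C(=C\[C@@H](O[Si](C)(C)C(C)(C)C)C(=O)/C(C)=C\CCl)C(OC)OC | intermediate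
12 | (5S,6R)-6-[(tert-butyldimethylsilyl)oxy]-5-(2,2-dimethoxyacetyl)-2-methylcyclohex-2-en-1-one | COC(OC)C(=O)[C@H]1CC=C(C)C(=O)[C@@H]1O[Si](C)(C)C(C)(C)C | intermediate
13 | (5R,6R)-6-[(tert-butyldimethylsilyl)oxy]-5-(3,3-dimethoxyprop-1-en-2-yl)-2-methylcyclohex-2-en-1-one | COC(OC)C(=C)[C@H]1CC=C(C)C(=O)[C@@H]1O[Si](C)(C)C(C)(C)C | intermediate
14 | 2-[(1R,6R)-6-[(tert-butyldimethylsilyl)oxy]-4-methyl-5-oxocyclohex-3-en-1-yl]prop-2-enal | O=CC(=C)[C@H]1CC=C(C)C(=O)[C@@H]1O[Si](C)(C)C(C)(C)C | intermediate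
15 | 3-hydroxy-3-methylbutan-2-one | CC(=O)C(C)(C)O | starting material
16 | 3-methyl-2,3-bis[(trimethylsilyl)oxy]but-1-ene | C=C(O[Si](C)(C)C)C(C)(C)O[Si](C)(C)C | intermediate
17 | (5R,6R)-6-[(tert-butyldimethylsilyl)oxy]-5-{(3S)-3-hydroxy-6-methyl-5-oxo-6-[(trimethylsilyl)oxy]hept-1-en-2-yl}-2-methylcyclohex-2-en-1-one | C=C([C@H](CC(=O)C(C)(C)O[Si](C)(C)C)O)[C@H]1CC=C(C)C(=O)[C@@H]1O[Si](C)(C)C(C)(C)C | intermediate
18 | (5R,6R)-6-[(tert-butyldimethylsilyl)oxy]-5-[(3S,5S)-3,5,6-trihydroxy-6-methylhept-1-en-2-yl]-2-methylcyclohex-2-en-1-one | C=C([C@H](C[C@H](O)C(C)(C)O)O)[C@H]1CC=C(C)C(=O)[C@@H]1O[Si](C)(C)C(C)(C)C | intermediate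
19 | (5R,6R)-6-[(tert-butyldimethylsilyl)oxy]-5-{(3S)-3-hydroxy-4-[(4S)-2,2,5,5-tetramethyl-1,3-dioxolan-4-yl]but-1-en-2-yl}-2-methylcyclohex-2-en-1-one | C=C([C@H](C[C@@H]2OC(C)(C)OC2(C)C)O)[C@H]1CC=C(C)C(=O)[C@@H]1O[Si](C)(C)C(C)(C)C | intermediate
20 | (3S)-2-[(1R,6R)-6-[(tert-butyldimethylsilyl)oxy]-4-methyl-5-oxocyclohex-3-en-1-yl]-4-[(4S)-2,2,5,5-tetramethyl-1,3-dioxolan-4-yl]but-1-en-3-yl (2Z)-2-methylbut-2-enoate | C=C([C@H](C[C@@H]2OC(C)(C)OC2(C)C)OC(=O)/C(C)=C\C)[C@H]1CC=C(C)C(=O)[C@@H]1O[Si](C)(C)C(C)(C)C | intermediate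
21 | (3S)-2-[(1R,6R)-6-hydroxy-4-methyl-5-oxocyclohex-3-en-1-yl]-4-[(4S)-2,2,5,5-tetramethyl-1,3-dioxolan-4-yl]but-1-en-3-yl (2Z)-2-methylbut-2-enoate | C=C([C@H](C[C@@H]2OC(C)(C)OC2(C)C)OC(=O)/C(C)=C\C)[C@H]1CC=C(C)C(=O)[C@@H]1O | intermediate
22 | (1S,6R)-3-methyl-6-{(3S)-3-{[(2Z)-2-methylbut-2-enoyl]oxy}-4-[(4S)-2,2,5,5-tetramethyl-1,3-dioxolan-4-yl]but-1-en-2-yl}-2-oxocyclohex-3-en-1-yl (2Z)-2-methylbut-2-enoate | C=C([C@H](C[C@@H]2OC(C)(C)OC2(C)C)OC(=O)/C(C)=C\C)[C@H]1CC=C(C)C(=O)[C@H]1OC(=O)/C(C)=C\C | intermediate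
23 | (1S,6R)-6-{(3S,5S)-5,6-dihydroxy-6-methyl-3-{[(2Z)-2-methylbut-2-enoyl]oxy}hept-1-en-2-yl}-3-methyl-2-oxocyclohex-3-en-1-yl (2Z)-2-methylbut-2-enoate | C=C([C@H](C[C@H](O)C(C)(C)O)OC(=O)/C(C)=C\C)[C@H]1CC=C(C)C(=O)[C@H]1OC(=O)/C(C)=C\C | intermediate
24 | (1S,2R,6R)-6-{(3S,5S)-5,6-dihydroxy-6-methyl-3-{[(2Z)-2-methylbut-2-enoyl]oxy}hept-1-en-2-yl}-2-hydroxy-3-methylcyclohex-3-en-1-yl (2Z)-2-methylbut-2-enoate | C=C([C@H](C[C@H](O)C(C)(C)O)OC(=O)/C(C)=C\C)[C@H]1CC=C(C)[C@@H](O)[C@H]1OC(=O)/C(C)=C\C | intermediate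
25 | (1S,2S,3S,4R,6R)-4-{(3S,5S)-5,6-dihydroxy-6-methyl-3-{[(2Z)-2-methylbut-2-enoyl]oxy}hept-1-en-2-yl}-2-hydroxy-1-methyl-7-oxabicyclo[4.1.0]heptan-3-yl (2Z)-2-methylbut-2-enoate | C=C([C@H](C[C@H](O)C(C)(C)O)OC(=O)/C(C)=C\C)[C@H]1C[C@H]2O[C@@]2(C)[C@@H](O)[C@H]1OC(=O)/C(C)=C\C | target

**Counts.** Total steps: 17. Longest linear sequence: 14 steps (1, 2, 5, 6, 7, 9, 10, 11, 12, 13, 14, 15, 16, 17).

**Steps most likely to fail**

Step 5 (proposed new method). The annulation may fail through a second addition of the alkenyllithium after early collapse of the tetrahedral adduct, through β-elimination of silanolate from the enolate before ring closure, or through self-coupling of the chloroalkenyllithium. The fallback is stepwise and uses known chemistry; it sets out from 4 (with 7 as the source of the four-carbon unit) and returns at 12. Alcohol 7 is converted with CBr4 and PPh3 into (Z)-1-bromo-3-iodobut-2-ene F1. The lithium enolate of 4 (lithium diisopropylamide, THF/DMPU, −78 → −40 °C) is alkylated with F1, expected anti to the silyloxy group, to give ethyl (2R,3S,5Z)-2-[(tert-butyldimethylsilyl)oxy]-3-(2,2-dimethoxyacetyl)-6-iodohept-5-enoate F2. Reduction of ester and ketone with i-Bu2AlH gives the iodo diol F3, and Dess–Martin oxidation gives (2R,3S,5Z)-2-[(tert-butyldimethylsilyl)oxy]-3-(2,2-dimethoxyacetyl)-6-iodohept-5-enal F4. Intramolecular Nozaki–Hiyama–Kishi addition of the alkenyl iodide to the aldehyde (CrCl2, catalytic NiCl2, DMSO; the ketone is tolerated) closes the ring to (5S,6R)-6-[(tert-butyldimethylsilyl)oxy]-5-(2,2-dimethoxyacetyl)-2-methylcyclohex-2-en-1-ol F5, and Dess–Martin oxidation of the allylic alcohol gives 12.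

Step 6. The titanium–zinc reagent may also methylenate the ring carbonyl, or its Lewis acidity may ionise the dimethyl acetal. The fallback removes the competition by carrying the ring carbon at the alcohol level; it sets out from 4 and returns at 13. Compound 4 is taken through F2, F3 and F4 to the cyclohexenol F5 as above. F5 has a single ketone, which is methylenated (Zn, CH2Br2, TiCl4) to (5R,6R)-6-[(tert-butyldimethylsilyl)oxy]-5-(3,3-dimethoxyprop-1-en-2-yl)-2-methylcyclohex-2-en-1-ol F6. Oxidation of the allylic alcohol with MnO2 then gives 13.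

Step 14. At the hindered α-ketol the Mitsunobu reaction may give elimination, partial retention through an acyloxyphosphonium pathway, or phosphine-induced isomerisation of the angelate to the tiglate. The fallback separates activation from displacement; it sets out from 21 and returns at 22. Alcohol 21 is converted (Tf2O, pyridine, CH2Cl2, −40 °C) into its C5 trifluoromethanesulfonate F7, which is displaced with inversion by caesium (2Z)-2-methylbut-2-enoate, CsO2CC(CH3)=CHCH3, with 18-crown-6 in toluene, to give 22.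

Further compounds
F1 | step 5 | (Z)-1-bromo-3-iodobut-2-ene | C/C(I)=C/CBr
F2 | step 5 | ethyl (2R,3S,5Z)-2-[(tert-butyldimethylsilyl)oxy]-3-(2,2-dimethoxyacetyl)-6-iodohept-5-enoate | CCOC(=O)[C@H](O[Si](C)(C)C(C)(C)C)[C@H](C/C=C(/C)I)C(=O)C(OC)OC
F3 | step 5 | (5Z)-2-[(tert-butyldimethylsilyl)oxy]-3-(1-hydroxy-2,2-dimethoxyethyl)-6-iodohept-5-en-1-ol, configuration at C2 and C3 as in F2, new carbinol as epimer mixture | OC[C@H](O[Si](C)(C)C(C)(C)C)[C@H](C/C=C(/C)I)C(O)C(OC)OC
F4 | step 5 | (2R,3S,5Z)-2-[(tert-butyldimethylsilyl)oxy]-3-(2,2-dimethoxyacetyl)-6-iodohept-5-enal | O=C[C@H](O[Si](C)(C)C(C)(C)C)[C@H](C/C=C(/C)I)C(=O)C(OC)OC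
F5 | step 5 | (5S,6R)-6-[(tert-butyldimethylsilyl)oxy]-5-(2,2-dimethoxyacetyl)-2-methylcyclohex-2-en-1-ol, C1 epimers | COC(OC)C(=O)[C@H]1CC=C(C)C(O)[C@@H]1O[Si](C)(C)C(C)(C)C
F6 | step 6 | (5R,6R)-6-[(tert-butyldimethylsilyl)oxy]-5-(3,3-dimethoxyprop-1-en-2-yl)-2-methylcyclohex-2-en-1-ol, C1 epimers | COC(OC)C(=C)[C@H]1CC=C(C)C(O)[C@@H]1O[Si](C)(C)C(C)(C)C
F7 | step 14 | (3S)-2-[(1R,6R)-4-methyl-5-oxo-6-{[(trifluoromethyl)sulfonyl]oxy}cyclohex-3-en-1-yl]-4-[(4S)-2,2,5,5-tetramethyl-1,3-dioxolan-4-yl]but-1-en-3-yl (2Z)-2-methylbut-2-enoate | C=C([C@H](C[C@@H]2OC(C)(C)OC2(C)C)OC(=O)/C(C)=C\C)[C@H]1CC=C(C)C(=O)[C@@H]1OS(=O)(=O)C(F)(F)F
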